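Retrosynthesis: the C2 acetate and C6 4-hydroxybenzoate C–O bonds and the C4–isopropyl bond are cut first, then the C5–C6 bond of ring B (aldol), and the C6 aldehyde and C9 ketone are folded back into a furan.
Enabling feature: C6(O)–C7=C8(CH3)–C9(=O) of ring B, with its cis alkene, is the four-carbon array of a 2-alkyl-3-methylfuran after oxidative opening, and the C4 carbonyl of ring A makes C5 the nucleophile that closes ring B.
Forward order: ring A is built from cyclopentane-1,3-dione (furylmethylation, methylation, desymmetrising reduction, carbonyl shift from C5 to C4); ring B then arises by furan opening and aldol closure; isopropyl addition and the two esters follow.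
Stereochemistry: C1 and C2 come together from one catalyst-controlled (CBS) reduction of the prochiral dione; C5 and C6 are set in the aldol closure (trans fusion, equatorial 6α-hydroxyl).
C4 is set by organocerium addition on the α face, anti to the angular methyl group.

Key step: step 9

Remark: framework numbering is C1 (methyl-bearing fusion carbon), C2 (acetoxy carbon), C3 (CH2), C4 (isopropyl carbinol), C5 (fusion CH) for ring A and C6 (aroyloxy carbon), C7=C8 (methyl on C8), C9 (ketone), C10 (CH2) for ring B; β is the face carrying the C1 methyl group, α the opposite face.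
Remark: 3-methylfuran-2-carbaldehyde is taken as a catalogue chemical, and the cyclopentanol formed by hydroboration is carried as a mixture of carbinol epimers because the next step removes that centre.

Step 1
Reactants: 1 cyclopentane-1,3-dione; 2 3-methylfuran-2-carbaldehyde
Product: 4 2-[(3-methylfuran-2-yl)methyl]cyclopentane-1,3-dione, via alkylidene dione 3 (not isolated)
Conditions: Hantzsch ester (1.1 equiv), L-proline (5 mol%), CH2Cl2, rt
Reagents that add atoms: none
Why: Proline-catalysed Knoevenagel condensation gives the alkylidene dione, which the Hantzsch ester reduces in situ by conjugate hydride transfer before a second dione can add (three-component reductive alkylation, routine for cyclic 1,3-diones and heteroaryl aldehydes); no stereocentre is formed.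

Step 2
Reactants: 4 2-[(3-methylfuran-2-yl)methyl]cyclopentane-1,3-dione; 5 iodomethane
Product: 6 2-methyl-2-[(3-methylfuran-2-yl)methyl]cyclopentane-1,3-dione
Conditions: MeI, KOH, H2O/1,4-dioxane, 60 °C
Reagents that add atoms: iodomethane, CI
Why: C-alkylation of the 2-substituted dione enolate in a protic medium, which favours carbon over oxygen, should give the prochiral 2,2-disubstituted dione; any O-methyl enol ether is separable and can be hydrolysed back to 4.

Step 3
Reactants: 6 2-methyl-2-[(3-methylfuran-2-yl)methyl]cyclopentane-1,3-dione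
Product: 7 (2R,3R)-3-hydroxy-2-methyl-2-[(3-methylfuran-2-yl)methyl]cyclopentan-1-one (hydroxyl cis to the furylmethyl group)
Conditions: (S)-2-methyl-CBS-oxazaborolidine (0.2 equiv), catecholborane, toluene, −78 → −40 °C; aq. NaOH work-up
Reagents that add atoms: none
Why: Corey–Bakshi–Shibata reduction used as a desymmetrisation: hydride enters from the methyl face, anti to the larger furylmethyl group, so the hydroxyl ends cis to that group, and the (S)-catalyst, reading the quaternary carbon as the large substituent, should select the carbonyl that gives the R carbinol, which fixes C1 and C2 of the target in one event.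

Step 4
Reactants: 7 (2R,3R)-3-hydroxy-2-methyl-2-[(3-methylfuran-2-yl)methyl]cyclopentan-1-one
Product: 8 (2R,3R)-3-[(tert-butyldimethylsilyl)oxy]-2-methyl-2-[(3-methylfuran-2-yl)methyl]cyclopentan-1-one
Conditions: TBSOTf, 2,6-lutidine, CH2Cl2, −78 → 0 °C
Reagents that add atoms: tert-butyldimethylsilyl trifluoromethanesulfonate, CC(C)(C)[Si](C)(C)OS(=O)(=O)C(F)(F)F
Why: Silyl triflate silylation copes with the hindered neopentyl alcohol and removes the risk of retro-aldol ring opening of the β-hydroxy ketone under the strong base of the next step.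

Step 5
Reactants: 8 (2R,3R)-3-[(tert-butyldimethylsilyl)oxy]-2-methyl-2-[(3-methylfuran-2-yl)methyl]cyclopentan-1-one
Product: 9 (4R,5R)-4-[(tert-butyldimethylsilyl)oxy]-5-methyl-5-[(3-methylfuran-2-yl)methyl]cyclopent-1-en-1-yl trifluoromethanesulfonate
Conditions: KN(SiMe3)2, PhNTf2, THF, −78 °C
Reagents that add atoms: N-phenylbis(trifluoromethanesulfonimide), O=S(=O)(N(c1ccccc1)S(=O)(=O)C(F)(F)F)C(F)(F)F
Why: The ketone has a single enolisable α-carbon (the other is quaternary), so enolate O-triflation gives one enol triflate, and the silyloxy group is not β to the enolate carbon and cannot be eliminated.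

Step 6
Reactants: 9 (4R,5R)-4-[(tert-butyldimethylsilyl)oxy]-5-methyl-5-[(3-methylfuran-2-yl)methyl]cyclopent-1-en-1-yl trifluoromethanesulfonate
Product: 10 tert-butyldimethyl{[(1R,2S)-2-methyl-2-[(3-methylfuran-2-yl)methyl]cyclopent-3-en-1-yl]oxy}silane
Conditions: Pd(OAc)2 (5 mol%), PPh3, HCO2H, n-Bu3N, DMF, 60 °C
Reagents that add atoms: none
Why: Palladium-catalysed formate reduction of an enol triflate (insertion of zerovalent palladium into the C–O bond, formate exchange, loss of CO2, reductive elimination) is well established for ring enol triflates next to quaternary carbons and should leave the furan and silyl ether untouched.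

Step 7
Reactants: 10 tert-butyldimethyl{[(1R,2S)-2-methyl-2-[(3-methylfuran-2-yl)methyl]cyclopent-3-en-1-yl]oxy}silane
Product: 12 (3R,4R)-4-[(tert-butyldimethylsilyl)oxy]-3-methyl-3-[(3-methylfuran-2-yl)methyl]cyclopentan-1-ol (carbinol epimers), via B-alkyl-9-BBN adduct 11 (not isolated)
Conditions: 9-BBN, THF, 0 °C → rt; then NaOH, H2O2, 0 °C
Reagents that add atoms: hydrogen peroxide, OO
Why: Hydroboration–oxidation: the bulky borane should place boron on the alkene carbon remote from the quaternary centre (future C4) and alkaline peroxide replaces boron by hydroxyl; the carbinol configuration does not matter, and any regioisomeric alcohol would be oxidised in step 8 back to ketone 8 and recycled.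

Step 8
Reactants: 12 (3R,4R)-4-[(tert-butyldimethylsilyl)oxy]-3-methyl-3-[(3-methylfuran-2-yl)methyl]cyclopentan-1-ol
Product: 13 (3S,4R)-4-[(tert-butyldimethylsilyl)oxy]-3-methyl-3-[(3-methylfuran-2-yl)methyl]cyclopentan-1-one
Conditions: Dess–Martin periodinane, NaHCO3, CH2Cl2, 0 °C → rt
Reagents that add atoms: none
Why: Dess–Martin oxidation under buffered, non-basic conditions should give the β-silyloxy ketone without β-elimination; steps 5 to 8 together move the carbonyl from C5 to C4, a 1,2-carbonyl transposition.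

Step 9
Reactants: 13 (3S,4R)-4-[(tert-butyldimethylsilyl)oxy]-3-methyl-3-[(3-methylfuran-2-yl)methyl]cyclopentan-1-one
Product: 15 (1R,3aR,4R,8aS)-1-[(tert-butyldimethylsilyl)oxy]-4-hydroxy-6,8a-dimethyl-1,2,3a,4,8,8a-hexahydroazulene-3,7-dione (trans-fused, 6α-hydroxyl in framework numbering), via Z-keto-enal 14 (not isolated)
Conditions: NBS (1.05 equiv), NaHCO3, acetone/H2O (10:1), −20 °C; cold extraction into CH2Cl2 without purification; then pyrrolidine (0.3 equiv), AcOH (0.3 equiv), CH2Cl2, 0 °C
Reagents that add atoms: water, O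
Why: Bromination of the furan at its free α-position (future C6), capture by water at the alkyl-bearing α-carbon (future C9) and loss of HBr open the ring to the Z-configured 4-oxo-2-enal 14, whose aldehyde has no α-hydrogen; pyrrolidinium acetate then turns the cyclopentanone, the only unconjugated ketone, into its enamines, and the C5 enamine adds to the C6 aldehyde before hydrolysis returns the catalyst. Both halves are known reaction types: buffered N-bromosuccinimide opening of 2-alkylfurans to cis-4-oxo-2-enals and amine-catalysed intramolecular ketone–aldehyde aldol addition of the enolexo kind. Ring B closes in a 7-(enolexo)-exo-trig mode, the Z alkene and the sp2 C9 holding C6 within reach of C5. C5 is fixed when the C4–C5 enamine of the closed bicycle is C-protonated on the α face, opposite the pseudo-axial C1 methyl group, giving the trans fusion that is also expected to be the more stable hydroazulenone, and C6 is selected by the reversibility of the addition, which should favour the pseudo-equatorial α-hydroxyl, cis to H-5 and hydrogen-bonded to the C4 carbonyl. The step needs addition from C5 to the aldehyde carbon only: a C3 enamine cannot reach C6 without forming a bridged ring, closure from C10 would be a 5-(enolendo) process through the less readily enolised conjugated ketone, and the aldehyde is the most electrophilic and least hindered acceptor because the alkene is α-branched at C8. Loss of water to the cross-conjugated dienone and amine-induced Z-to-E isomerisation of 14 are held back by working cold with a sub-stoichiometric amine salt and stopping once 14 is consumed.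

Step 10
Reactants: 15 (1R,3aR,4R,8aS)-1-[(tert-butyldimethylsilyl)oxy]-4-hydroxy-6,8a-dimethyl-1,2,3a,4,8,8a-hexahydroazulene-3,7-dione; 16 isopropylmagnesium chloride
Product: 17 (1R,3S,3aR,4R,8aS)-1-[(tert-butyldimethylsilyl)oxy]-3,4-dihydroxy-6,8a-dimethyl-3-(propan-2-yl)-2,3,3a,4,8,8a-hexahydroazulen-7(1H)-one
Conditions: CeCl3 (anhydrous, 4 equiv), i-PrMgCl (3.5 equiv), THF, −78 → −40 °C; aq. NH4Cl
Reagents that add atoms: isopropylmagnesium chloride, CC(C)[Mg]Cl
Why: Organocerium 1,2-addition to an enolisable ketone: the first equivalent forms the C6 alkoxide, whose six-membered chelate with the C4 carbonyl should activate that ketone over the conjugated C9 ketone (flanked by the neopentyl C10 and the methyl-bearing alkene), and the isopropyl group enters on the α face, anti to the axial C1 methyl group, to give the 4β-hydroxyl.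

Step 11
Reactants: 17 (1R,3S,3aR,4R,8aS)-1-[(tert-butyldimethylsilyl)oxy]-3,4-dihydroxy-6,8a-dimethyl-3-(propan-2-yl)-2,3,3a,4,8,8a-hexahydroazulen-7(1H)-one; 18 4-acetoxybenzoic acid
Product: 19 (1R,3S,3aR,4R,8aS)-1-[(tert-butyldimethylsilyl)oxy]-3-hydroxy-6,8a-dimethyl-7-oxo-3-(propan-2-yl)-1,2,3,3a,4,7,8,8a-octahydroazulen-4-yl 4-acetoxybenzoate
Conditions: DCC, DMAP (cat.), CH2Cl2, 0 °C → rt
Reagents that add atoms: 4-acetoxybenzoic acid, CC(=O)Oc1ccc(cc1)C(=O)O
Why: Steglich esterification of the secondary allylic C6 alcohol; the tertiary C4 alcohol does not acylate under these conditions, and the phenol of the acid is masked as its acetate.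

Step 12
Reactants: 19 (1R,3S,3aR,4R,8aS)-1-[(tert-butyldimethylsilyl)oxy]-3-hydroxy-6,8a-dimethyl-7-oxo-3-(propan-2-yl)-1,2,3,3a,4,7,8,8a-octahydroazulen-4-yl 4-acetoxybenzoate
Product: 20 (1R,3S,3aR,4R,8aS)-1,3-dihydroxy-6,8a-dimethyl-7-oxo-3-(propan-2-yl)-1,2,3,3a,4,7,8,8a-octahydroazulen-4-yl 4-acetoxybenzoate
Conditions: HF·pyridine, pyridine/THF, 0 °C → rt
Reagents that add atoms: none
Why: Buffered fluoride cleavage of the secondary silyl ether is non-basic and should spare both esters, the tertiary alcohol and the enone; any loss of the phenolic acetate would be repaired in step 13.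

Step 13
Reactants: 20 (1R,3S,3aR,4R,8aS)-1,3-dihydroxy-6,8a-dimethyl-7-oxo-3-(propan-2-yl)-1,2,3,3a,4,7,8,8a-octahydroazulen-4-yl 4-acetoxybenzoate
Product: 21 (1R,3S,3aR,4R,8aS)-1-acetoxy-3-hydroxy-6,8a-dimethyl-7-oxo-3-(propan-2-yl)-1,2,3,3a,4,7,8,8a-octahydroazulen-4-yl 4-acetoxybenzoate
Conditions: Ac2O, pyridine, DMAP (cat.), CH2Cl2, 0 °C
Reagents that add atoms: acetic anhydride, CC(=O)OC(C)=O
Why: Standard acetylation of the secondary C2 alcohol; the tertiary C4 alcohol should stay free at this temperature with only catalytic DMAP.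

Step 14
Reactants: 21 (1R,3S,3aR,4R,8aS)-1-acetoxy-3-hydroxy-6,8a-dimethyl-7-oxo-3-(propan-2-yl)-1,2,3,3a,4,7,8,8a-octahydroazulen-4-yl 4-acetoxybenzoate
Product: 22 (1R,3S,3aR,4R,8aS)-1-acetoxy-3-hydroxy-6,8a-dimethyl-7-oxo-3-(propan-2-yl)-1,2,3,3a,4,7,8,8a-octahydroazulen-4-yl 4-hydroxybenzoate (CNP0087181.6)
Conditions: K2CO3 (cat.), MeOH, 0 °C
Reagents that add atoms: none
Why: Base-catalysed methanolysis cleaves aryl acetates far faster than alkyl acetates or alkyl benzoates, so brief cold treatment should release only the phenol, and the phenoxide formed deactivates the aroyl ester further.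

Compound list
1 | cyclopentane-1,3-dione | O=C1CCC(=O)C1 | starting material
2 | 3-methylfuran-2-carbaldehyde | Cc1ccoc1C=O | starting material
3 | 2-[(3-methylfuran-2-yl)methylidene]cyclopentane-1,3-dione | Cc1ccoc1C=C1C(=O)CCC1=O | intermediate (not isolated)
4 | 2-[(3-methylfuran-2-yl)methyl]cyclopentane-1,3-dione | Cc1ccoc1CC1C(=O)CCC1=O | intermediate
5 | iodomethane | CI | starting material
6 | 2-methyl-2-[(3-methylfuran-2-yl)methyl]cyclopentane-1,3-dione | Cc1ccoc1CC1(C)C(=O)CCC1=O | intermediate
7 | (2R,3R)-3-hydroxy-2-methyl-2-[(3-methylfuran-2-yl)methyl]cyclopentan-1-one | Cc1ccoc1C[C@@]1(C)C(=O)CC[C@H]1O | intermediate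
8 | (2R,3R)-3-[(tert-butyldimethylsilyl)oxy]-2-methyl-2-[(3-methylfuran-2-yl)methyl]cyclopentan-1-one | Cc1ccoc1C[C@@]1(C)C(=O)CC[C@H]1O[Si](C)(C)C(C)(C)C | intermediate
9 | (4R,5R)-4-[(tert-butyldimethylsilyl)oxy]-5-methyl-5-[(3-methylfuran-2-yl)methyl]cyclopent-1-en-1-yl trifluoromethanesulfonate | Cc1ccoc1C[C@@]1(C)C(OS(=O)(=O)C(F)(F)F)=CC[C@H]1O[Si](C)(C)C(C)(C)C | intermediate
10 | tert-butyldimethyl{[(1R,2S)-2-methyl-2-[(3-methylfuran-2-yl)methyl]cyclopent-3-en-1-yl]oxy}silane | Cc1ccoc1C[C@@]1(C)C=CC[C@H]1O[Si](C)(C)C(C)(C)C | intermediate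
11 | 9-[(3R,4R)-4-[(tert-butyldimethylsilyl)oxy]-3-methyl-3-[(3-methylfuran-2-yl)methyl]cyclopentyl]-9-borabicyclo[3.3.1]nonane (boron-bearing carbon undefined) | Cc1ccoc1C[C@@]1(C)CC(B2C3CCCC2CCC3)C[C@H]1O[Si](C)(C)C(C)(C)C | intermediate (not isolated)
12 | (3R,4R)-4-[(tert-butyldimethylsilyl)oxy]-3-methyl-3-[(3-methylfuran-2-yl)methyl]cyclopentan-1-ol (carbinol epimers) | Cc1ccoc1C[C@@]1(C)CC(O)C[C@H]1O[Si](C)(C)C(C)(C)C | intermediate
13 | (3S,4R)-4-[(tert-butyldimethylsilyl)oxy]-3-methyl-3-[(3-methylfuran-2-yl)methyl]cyclopentan-1-one | Cc1ccoc1C[C@@]1(C)CC(=O)C[C@H]1O[Si](C)(C)C(C)(C)C | intermediate (key-step precursor)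
14 | (2Z)-5-[(1R,2R)-2-[(tert-butyldimethylsilyl)oxy]-1-methyl-4-oxocyclopentyl]-3-methyl-4-oxopent-2-enal | O=C/C=C(C)\C(=O)C[C@@]1(C)CC(=O)C[C@H]1O[Si](C)(C)C(C)(C)C | intermediate (not isolated)
15 | (1R,3aR,4R,8aS)-1-[(tert-butyldimethylsilyl)oxy]-4-hydroxy-6,8a-dimethyl-1,2,3a,4,8,8a-hexahydroazulene-3,7-dione | CC(C)(C)[Si](C)(C)O[C@@H]1CC(=O)[C@H]2[C@H](O)C=C(C)C(=O)C[C@]12C | intermediate (key-step product)
16 | isopropylmagnesium chloride | CC(C)[Mg]Cl | starting material
17 | (1R,3S,3aR,4R,8aS)-1-[(tert-butyldimethylsilyl)oxy]-3,4-dihydroxy-6,8a-dimethyl-3-(propan-2-yl)-2,3,3a,4,8,8a-hexahydroazulen-7(1H)-one | CC(C)(C)[Si](C)(C)O[C@@H]1C[C@](O)(C(C)C)[C@H]2[C@H](O)C=C(C)C(=O)C[C@]12C | intermediate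
18 | 4-acetoxybenzoic acid | CC(=O)Oc1ccc(cc1)C(=O)O | starting material
19 | (1R,3S,3aR,4R,8aS)-1-[(tert-butyldimethylsilyl)oxy]-3-hydroxy-6,8a-dimethyl-7-oxo-3-(propan-2-yl)-1,2,3,3a,4,7,8,8a-octahydroazulen-4-yl 4-acetoxybenzoate | CC(C)(C)[Si](C)(C)O[C@@H]1C[C@](O)(C(C)C)[C@H]2[C@H](OC(=O)c3ccc(OC(C)=O)cc3)C=C(C)C(=O)C[C@]12C | intermediate
20 | (1R,3S,3aR,4R,8aS)-1,3-dihydroxy-6,8a-dimethyl-7-oxo-3-(propan-2-yl)-1,2,3,3a,4,7,8,8a-octahydroazulen-4-yl 4-acetoxybenzoate | O[C@@H]1C[C@](O)(C(C)C)[C@H]2[C@H](OC(=O)c3ccc(OC(C)=O)cc3)C=C(C)C(=O)C[C@]12C | intermediate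
21 | (1R,3S,3aR,4R,8aS)-1-acetoxy-3-hydroxy-6,8a-dimethyl-7-oxo-3-(propan-2-yl)-1,2,3,3a,4,7,8,8a-octahydroazulen-4-yl 4-acetoxybenzoate | CC(=O)O[C@@H]1C[C@](O)(C(C)C)[C@H]2[C@H](OC(=O)c3ccc(OC(C)=O)cc3)C=C(C)C(=O)C[C@]12C | intermediate
22 | (1R,3S,3aR,4R,8aS)-1-acetoxy-3-hydroxy-6,8a-dimethyl-7-oxo-3-(propan-2-yl)-1,2,3,3a,4,7,8,8a-octahydroazulen-4-yl 4-hydroxybenzoate | CC(=O)O[C@@H]1C[C@](O)(C(C)C)[C@H]2[C@H](OC(=O)c3ccc(O)cc3)C=C(C)C(=O)C[C@]12C | target

Total step count: 14.
Longest linear sequence: 14 steps (1 and 2 to 22).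

Steps most likely to fail

Step 9. Process at risk: facial selectivity at the aldehyde rests only on the reversibility of the addition, so the closure may deliver or settle on the C6 β-hydroxyl instead of the α-alcohol. The same step is also the one most exposed to loss of water from the aldol and to a closure that stops at the cis ring fusion; the fallback below answers only the C6 outcome. Fallback (sets out from 13, returns at 17): C6 is set by reduction instead of by the aldol. The opening and closure are run as written and the C6-epimeric aldol F1 is carried on. Organocerium addition under the conditions of step 10 would give the C6-epimeric diol F2. MnO2 in CH2Cl2 should oxidise only the allylic C6 alcohol, giving the ene-dione F3. Me4NBH(OAc)3 in MeCN/AcOH at −20 °C, bound to the tertiary C4 hydroxyl, should then deliver hydride internally to the β face of the C6 carbonyl (hydroxyl-directed anti-1,3 reduction), leave the unbound C9 ketone alone and give 17.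

Step 10. Process at risk: loss of chemoselectivity and conversion with a branched nucleophile that carries β-hydrogens, through attack at the C9 carbonyl, enolisation or hydride transfer at C4, or retro-aldol opening of the C6 alkoxide. Fallback (sets out from 15, returns at 17): the three carbons are delivered as an sp2 nucleophile and the alkene is reduced afterwards. 2-Propenylmagnesium bromide with CeCl3 in THF at −78 °C, a smaller reagent with no β-hydrogen to transfer, would give the isopropenyl carbinol F4. Hydrogenation with RhCl(PPh3)3 should saturate the terminal 1,1-disubstituted alkene and leave the trisubstituted, conjugated C7=C8 bond, giving 17.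

Step 12. Process at risk: slow cleavage of the neopentyl-type C2 silyl ether, so that prolonged fluoride exposure starts to cleave or shift the ester groups or to dehydrate the tertiary carbinol. Fallback (sets out from 17, returns at 20): the silyl group is removed before any ester is present. Bu4NF in THF, where warming is tolerable, would give the triol F5. Steglich esterification with one equivalent of 18 at 0 °C should then acylate the allylic C6 hydroxyl ahead of the C2 hydroxyl, which is flanked by the quaternary C1, and ahead of the tertiary C4 hydroxyl, giving 20, which continues with step 13.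

Further compounds
F1 | step 9 | (1R,3aR,4S,8aS)-1-[(tert-butyldimethylsilyl)oxy]-4-hydroxy-6,8a-dimethyl-1,2,3a,4,8,8a-hexahydroazulene-3,7-dione (C6 epimer of 15) | CC(C)(C)[Si](C)(C)O[C@@H]1CC(=O)[C@H]2[C@@H](O)C=C(C)C(=O)C[C@]12C
F2 | step 9 | (1R,3S,3aR,4S,8aS)-1-[(tert-butyldimethylsilyl)oxy]-3,4-dihydroxy-6,8a-dimethyl-3-(propan-2-yl)-2,3,3a,4,8,8a-hexahydroazulen-7(1H)-one (C6 epimer of 17) | CC(C)(C)[Si](C)(C)O[C@@H]1C[C@](O)(C(C)C)[C@H]2[C@@H](O)C=C(C)C(=O)C[C@]12C
F3 | step 9 | (1R,3S,3aS,8aS)-1-[(tert-butyldimethylsilyl)oxy]-3-hydroxy-6,8a-dimethyl-3-(propan-2-yl)-1,2,3,3a,8,8a-hexahydroazulene-4,7-dione | CC(C)(C)[Si](C)(C)O[C@@H]1C[C@](O)(C(C)C)[C@H]2C(=O)C=C(C)C(=O)C[C@]12C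
F4 | step 10 | (1R,3R,3aR,4R,8aS)-1-[(tert-butyldimethylsilyl)oxy]-3,4-dihydroxy-6,8a-dimethyl-3-(prop-1-en-2-yl)-2,3,3a,4,8,8a-hexahydroazulen-7(1H)-one | CC(C)(C)[Si](C)(C)O[C@@H]1C[C@](O)(C(C)=C)[C@H]2[C@H](O)C=C(C)C(=O)C[C@]12C
F5 | step 12 | (1R,3S,3aR,4R,8aS)-1,3,4-trihydroxy-6,8a-dimethyl-3-(propan-2-yl)-2,3,3a,4,8,8a-hexahydroazulen-7(1H)-one | O[C@@H]1C[C@](O)(C(C)C)[C@H]2[C@H](O)C=C(C)C(=O)C[C@]12C
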